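## Retrosynthetic overview

1. Feature: in ring B, C2 carries a carboxyl group and lies between C1 (bearing ring C) and C3 (bearing the second carboxyl). Taking C3 out of ring B leaves the five-membered ring C4–C4a–C8a–C1–C2. That ring is a 3-aryl-1-indanone-2-carboxylate, the retron of an aromatic Nazarov cyclisation.
2. Last disconnections: five benzyl ethers and three methyl esters are removed. Before that, the O3'–Cα bond of the (E)-enol ether is made by copper catalysis from phenol 13 and (E)-α-iodocinnamate 19, whose geometry comes from a syn hydrostannation.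
3. C4–H derives from the C4 enol of tetralone β-keto ester 10 through its triflate. The same palladium/formate operation frees O3' from its allyl group.
4. Key disconnection: C3–C4 of ring B. Indanone 8, with a CH2CO2Me arm on quaternary C2, is opened by methoxide at C4–C2 and reclosed through the arm carbon (five- to six-membered ring).
5. Ring order: rings A, C and D are bought. The five-membered carbocycle comes first (Nazarov, sets C1), then ring B by ring expansion (sets C2). Indanone 8 arises from keto ester 2, aldehyde 4 and methyl bromoacetate 7 in three steps.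

Key step: step 6

**Numbering.** Target locants are used for the six-membered series: C1 is aryl-bearing, followed by C2, C3 and C4. Ring A is the benzo ring, ring B the carbocycle, ring C the pendant aryl and ring D the cinnamate aryl. In indanones 6 and 8 the indanone locants C1, C2, C3 correspond to target C4, C2, C1.

**Protecting groups.** Every phenol that ends free is carried as a benzyl ether and released at −78 °C without hydrogen. Hydrogenolysis would saturate C3=C4 and the enol ether, and hot ether cleavage would endanger the less stable E geometry. O3' alone is an allyl ether. All esters are methyl, so methoxide cannot scramble them. From 19 onward light is excluded.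

**Assumption.** The (S,S) enantiomer of 2,2'-(propane-2,2-diyl)bis(4-phenyl-4,5-dihydro-1,3-oxazole) (Ph-box) is taken to give (3R)-6. The sense of induction is to be checked on the first run, and the equally available (R,R) ligand is used if it proves opposite.

## Route

Step 1
Reactants: 1 1-[3,4-bis(benzyloxy)phenyl]ethan-1-one
Product: 2 methyl 3-[3,4-bis(benzyloxy)phenyl]-3-oxopropanoate
Conditions: NaH (2.5 equiv), (MeO)2CO (5 equiv), THF, reflux; AcOH quench
Reagents that add atoms: dimethyl carbonate, COC(=O)OC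
Why: Crossed Claisen condensation of the methyl ketone enolate with dimethyl carbonate, pulled to completion by irreversible deprotonation of the β-keto ester, with benzyl ethers inert to NaH.

Step 2
Reactants: 3 4-(benzyloxy)-3-hydroxybenzaldehyde
Product: 4 3-(allyloxy)-4-(benzyloxy)benzaldehyde
Conditions: allyl bromide (1.2 equiv), K2CO3 (1.5 equiv), DMF, rt
Reagents that add atoms: allyl bromide, C=CCBr
Why: Williamson ether synthesis on the only free phenol, which marks O3' of ring C with a group orthogonal to benzyl.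

Step 3
Reactants: 2 methyl 3-[3,4-bis(benzyloxy)phenyl]-3-oxopropanoate; 4 3-(allyloxy)-4-(benzyloxy)benzaldehyde
Product: 5 methyl (E)-3-[3-(allyloxy)-4-(benzyloxy)phenyl]-2-[3,4-bis(benzyloxy)benzoyl]prop-2-enoate
Conditions: piperidine (0.2 equiv), AcOH (0.2 equiv), toluene, Dean–Stark, reflux
Reagents that add atoms: none
Why: Knoevenagel condensation with azeotropic removal of water, expected to favour the isomer with aryl trans to the ester, the geometry being of no consequence because the isomers interconvert under the Lewis acid of step 4.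

Step 4
Reactants: 5 methyl (E)-3-[3-(allyloxy)-4-(benzyloxy)phenyl]-2-[3,4-bis(benzyloxy)benzoyl]prop-2-enoate
Product: 6 methyl (2S,3R)-3-[3-(allyloxy)-4-(benzyloxy)phenyl]-5,6-bis(benzyloxy)-1-oxo-2,3-dihydro-1H-indene-2-carboxylate
Conditions: Cu(OTf)2 (10 mol %), (S,S)-Ph-box (11 mol %), 4 Å MS, ClCH2CH2Cl, 60 °C
Reagents that add atoms: none
Why: Polarised aromatic Nazarov cyclisation in which the divalent copper–bis(oxazoline) complex chelates the ketone and ester oxygens, the 4π conrotatory closure joins the benzylidene carbon to the ring A carbon para to the 3-benzyloxy group (hence the 5,6-dioxygenated indanone), the C2-symmetric ligand favours one sense of conrotation and thereby sets indanone C3 (C1 of the target) as R, and the enolisable C2 relaxes to the trans (2S) arrangement.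

Step 5
Reactants: 6 methyl (2S,3R)-3-[3-(allyloxy)-4-(benzyloxy)phenyl]-5,6-bis(benzyloxy)-1-oxo-2,3-dihydro-1H-indene-2-carboxylate; 7 methyl bromoacetate
Product: 8 methyl (2R,3R)-3-[3-(allyloxy)-4-(benzyloxy)phenyl]-5,6-bis(benzyloxy)-2-(2-methoxy-2-oxoethyl)-1-oxo-2,3-dihydro-1H-indene-2-carboxylate
Conditions: K2CO3 (1.5 equiv), acetone, 40 °C
Reagents that add atoms: methyl bromoacetate (7), COC(=O)CBr
Why: SN2 C-alkylation of the soft β-keto ester enolate, in which the bromide approaches the indanone face opposite to the neighbouring aryl group and so puts the acetate arm trans to it (2R), a centre that step 6 erases again, while quaternisation makes the keto ester non-enolisable as the key step requires.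

Step 6
Reactants: 8 methyl (2R,3R)-3-[3-(allyloxy)-4-(benzyloxy)phenyl]-5,6-bis(benzyloxy)-2-(2-methoxy-2-oxoethyl)-1-oxo-2,3-dihydro-1H-indene-2-carboxylate
Product: 10 dimethyl (1R,2S)-1-[3-(allyloxy)-4-(benzyloxy)phenyl]-6,7-bis(benzyloxy)-4-hydroxy-1,2-dihydronaphthalene-2,3-dicarboxylate, via ring-opened triester 9 (not isolated)
Conditions: NaOMe (3 equiv), degassed MeOH/THF 1:1, 65 °C, Ar; poured into cold 1 M HCl
Reagents that add atoms: sodium methoxide, C[O-].[Na+] (its OMe sits on C4 in 9 and leaves again on ring closure, so 10 is an isomer of 8)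
Why: The sequence opens with attack of methoxide on the C4 carbonyl of 8, which cannot enolise and is strained in the five-membered ring, and the adduct collapses in a retro-Dieckmann sense with rupture of C4–C2, turning C4 into a methyl benzoate and C2 into the ester enolate of 9. Proton exchange in methanol moves the charge to the arm CH2 (the future C3), whose enolate attacks the benzoate carbonyl in a 6-(enolexo)-exo-trig Dieckmann closure that forms C3–C4 and ring B and gives the methoxide back. The closest known reaction type is the alkoxide-induced retro-Dieckmann/Dieckmann reorganisation of fully substituted cyclic β-keto esters, the all-carbon relative of the Gabriel–Colman rearrangement. The selectivity required is six- over five-membered closure: every event is reversible, attack at an ester only exchanges methoxide, reclosure through C2 merely regenerates 8, and 10 alone owns an acidic C3–H, so its deprotonation by the excess base empties the whole equilibrium into ring B. C1 is attached to no carbonyl group at any stage, lies beyond the reach of methoxide and should retain its R configuration. C2 is flattened in 9 and is set anew under thermodynamic control by C1, the trans (2S) arrangement with aryl and ester both pseudoaxial escaping the aryl/ester gauche contact and the allylic strain against the C3 ester, while exclusion of oxygen keeps the dihydronaphthol enolate from aromatising.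

Step 7
Reactants: 10 dimethyl (1R,2S)-1-[3-(allyloxy)-4-(benzyloxy)phenyl]-6,7-bis(benzyloxy)-4-hydroxy-1,2-dihydronaphthalene-2,3-dicarboxylate
Product: 11 dimethyl (1R,2S)-1-[3-(allyloxy)-4-(benzyloxy)phenyl]-6,7-bis(benzyloxy)-4-{[(trifluoromethyl)sulfonyl]oxy}-1,2-dihydronaphthalene-2,3-dicarboxylate
Conditions: Tf2O (1.2 equiv), iPr2NEt (1.5 equiv), CH2Cl2, −78 to 0 °C
Reagents that add atoms: triflic anhydride, O=S(=O)(OS(=O)(=O)C(F)(F)F)C(F)(F)F
Why: O-Sulfonylation of the fully enolised β-keto ester with a hindered amine at low temperature, conditions under which the much less acidic C2–H is not removed and the trans relationship is kept.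

Step 8
Reactants: 11 dimethyl (1R,2S)-1-[3-(allyloxy)-4-(benzyloxy)phenyl]-6,7-bis(benzyloxy)-4-{[(trifluoromethyl)sulfonyl]oxy}-1,2-dihydronaphthalene-2,3-dicarboxylate
Product: 13 dimethyl (1R,2S)-6,7-bis(benzyloxy)-1-[4-(benzyloxy)-3-hydroxyphenyl]-1,2-dihydronaphthalene-2,3-dicarboxylate, via allyl ether 12 (not isolated)
Conditions: Pd(OAc)2 (5 mol %), PPh3 (20 mol %), HCO2H (6 equiv), Et3N (8 equiv), DMF, 60 °C
Reagents that add atoms: none
Why: Zerovalent palladium formed in the flask inserts into the electron-poor C4–OTf bond and formate supplies hydride after loss of CO2 (palladium/formate hydrogenolysis of a vinyl triflate), after which the same catalyst ionises the allyl aryl ether to a π-allyl complex that formate reduces to propene (Tsuji–Trost-type deallylation), leaving benzyl ethers, esters, C3=C4 and both stereocentres alone.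

Step 9
Reactants: 14 3,4-bis(benzyloxy)benzaldehyde
Product: 15 1,2-bis(benzyloxy)-4-(2,2-dibromoethenyl)benzene
Conditions: CBr4 (2 equiv), PPh3 (4 equiv), CH2Cl2, 0 °C
Reagents that add atoms: carbon tetrabromide, BrC(Br)(Br)Br
Why: First stage of the Corey–Fuchs homologation, a Wittig-type olefination of the aldehyde by the dibromomethylene ylide generated from CBr4 and PPh3.

Step 10
Reactants: 15 1,2-bis(benzyloxy)-4-(2,2-dibromoethenyl)benzene
Product: 17 methyl 3-[3,4-bis(benzyloxy)phenyl]prop-2-ynoate, via lithium acetylide 16 (not isolated)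
Conditions: n-BuLi (2.1 equiv), THF, −78 °C; then ClCO2Me (1.3 equiv), −78 °C to rt
Reagents that add atoms: methyl chloroformate, COC(=O)Cl; n-butyllithium, [Li]CCCC (lithium in 16 only)
Why: Second stage of the Corey–Fuchs sequence, in which bromine–lithium exchange, loss of LiBr with a Fritsch–Buttenberg–Wiechell shift and deprotonation give the acetylide, which is acylated by the chloroformate.

Step 11
Reactants: 17 methyl 3-[3,4-bis(benzyloxy)phenyl]prop-2-ynoate
Product: 18 methyl (E)-3-[3,4-bis(benzyloxy)phenyl]-2-(tributylstannyl)prop-2-enoate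
Conditions: Bu3SnH (1.1 equiv), Pd(PPh3)4 (2 mol %), THF, 0 °C to rt
Reagents that add atoms: tributyltin hydride, CCCC[SnH](CCCC)CCCC
Why: Palladium-catalysed hydrostannation of a 2-alkynoate, a syn addition that places tin on the carbon next to the ester and hydrogen on the aryl-bearing carbon, so that aryl and ester end cis and tin trans to aryl (E).

Step 12
Reactants: 18 methyl (E)-3-[3,4-bis(benzyloxy)phenyl]-2-(tributylstannyl)prop-2-enoate
Product: 19 methyl (E)-3-[3,4-bis(benzyloxy)phenyl]-2-iodoprop-2-enoate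
Conditions: I2 (1.0 equiv), CH2Cl2, 0 °C, dark
Reagents that add atoms: iodine, II
Why: Iododestannylation, an ipso electrophilic substitution at the sp2 carbon that proceeds with retention, run cold, dark and without excess iodine so that the less stable E isomer is not equilibrated.

Step 13
Reactants: 13 dimethyl (1R,2S)-6,7-bis(benzyloxy)-1-[4-(benzyloxy)-3-hydroxyphenyl]-1,2-dihydronaphthalene-2,3-dicarboxylate; 19 methyl (E)-3-[3,4-bis(benzyloxy)phenyl]-2-iodoprop-2-enoate
Product: 20 dimethyl (1R,2S)-6,7-bis(benzyloxy)-1-[4-(benzyloxy)-3-({(E)-1-[3,4-bis(benzyloxy)phenyl]-3-methoxy-3-oxoprop-1-en-2-yl}oxy)phenyl]-1,2-dihydronaphthalene-2,3-dicarboxylate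
Conditions: CuI (10 mol %), N,N-dimethylglycine·HCl (30 mol %), Cs2CO3 (2 equiv), dioxane, 60 °C, Ar, dark
Reagents that add atoms: none
Why: Ullmann-type copper-catalysed O-vinylation of a phenol with a vinyl iodide, which passes through oxidative addition and reductive elimination at copper with retention of alkene geometry, helped by the cis placement of H and I in 19 that disfavours anti elimination to the alkynoate.

Step 14
Reactants: 20 dimethyl (1R,2S)-6,7-bis(benzyloxy)-1-[4-(benzyloxy)-3-({(E)-1-[3,4-bis(benzyloxy)phenyl]-3-methoxy-3-oxoprop-1-en-2-yl}oxy)phenyl]-1,2-dihydronaphthalene-2,3-dicarboxylate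
Product: 21 (1R,2S)-6,7-bis(benzyloxy)-1-[4-(benzyloxy)-3-({(E)-2-[3,4-bis(benzyloxy)phenyl]-1-carboxyethenyl}oxy)phenyl]-1,2-dihydronaphthalene-2,3-dicarboxylic acid
Conditions: LiOH·H2O (12 equiv), THF/MeOH/H2O, rt to 40 °C, dark; 1 M HCl to pH 2
Reagents that add atoms: lithium hydroxide, [Li+].[OH-]
Why: Saponification of the three methyl esters while all phenols are still masked, so that no oxidisable catecholate is present, any reversible deprotonation at C2 returns the favoured trans isomer under control of the untouched C1, and each carboxylate formed lowers the remaining C–H acidity.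

Step 15
Reactants: 21 (1R,2S)-6,7-bis(benzyloxy)-1-[4-(benzyloxy)-3-({(E)-2-[3,4-bis(benzyloxy)phenyl]-1-carboxyethenyl}oxy)phenyl]-1,2-dihydronaphthalene-2,3-dicarboxylic acid
Product: 22 (1R,2S)-1-[3-({(E)-1-carboxy-2-(3,4-dihydroxyphenyl)ethenyl}oxy)-4-hydroxyphenyl]-6,7-dihydroxy-1,2-dihydronaphthalene-2,3-dicarboxylic acid (CNP0241205.1)
Conditions: BCl3 (1 M in CH2Cl2, 15 equiv), C6HMe5 (20 equiv), CH2Cl2, −78 °C, dark; THF/H2O quench
Reagents that add atoms: none
Why: Lewis-acid debenzylation of aryl benzyl ethers by BCl3 with pentamethylbenzene as non-basic benzyl cation scavenger, which operates at −78 °C without hydrogen and should therefore spare C3=C4, the E enol ether and both stereocentres.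

## Compound list

1 | 1-[3,4-bis(benzyloxy)phenyl]ethan-1-one | CC(=O)c1ccc(OCc2ccccc2)c(OCc2ccccc2)c1 | starting material
2 | methyl 3-[3,4-bis(benzyloxy)phenyl]-3-oxopropanoate | COC(=O)CC(=O)c1ccc(OCc2ccccc2)c(OCc2ccccc2)c1 | intermediate
3 | 4-(benzyloxy)-3-hydroxybenzaldehyde | O=Cc1ccc(OCc2ccccc2)c(O)c1 | starting material
4 | 3-(allyloxy)-4-(benzyloxy)benzaldehyde | O=Cc1ccc(OCc2ccccc2)c(OCC=C)c1 | intermediate
5 | methyl (E)-3-[3-(allyloxy)-4-(benzyloxy)phenyl]-2-[3,4-bis(benzyloxy)benzoyl]prop-2-enoate | COC(=O)/C(=C/c1ccc(OCc2ccccc2)c(OCC=C)c1)C(=O)c1ccc(OCc2ccccc2)c(OCc2ccccc2)c1 | intermediate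
6 | methyl (2S,3R)-3-[3-(allyloxy)-4-(benzyloxy)phenyl]-5,6-bis(benzyloxy)-1-oxo-2,3-dihydro-1H-indene-2-carboxylate (trans) | O=C1c2cc(OCc3ccccc3)c(OCc3ccccc3)cc2[C@@H](c2ccc(OCc3ccccc3)c(OCC=C)c2)[C@@H]1C(=O)OC | intermediate
7 | methyl bromoacetate | COC(=O)CBr | starting material
8 | methyl (2R,3R)-3-[3-(allyloxy)-4-(benzyloxy)phenyl]-5,6-bis(benzyloxy)-2-(2-methoxy-2-oxoethyl)-1-oxo-2,3-dihydro-1H-indene-2-carboxylate (acetate arm trans to aryl; key-step precursor) | O=C1c2cc(OCc3ccccc3)c(OCc3ccccc3)cc2[C@@H](c2ccc(OCc3ccccc3)c(OCC=C)c2)[C@@]1(CC(=O)OC)C(=O)OC | intermediate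
9 | dimethyl 2-{(R)-[3-(allyloxy)-4-(benzyloxy)phenyl][4,5-bis(benzyloxy)-2-(methoxycarbonyl)phenyl]methyl}butanedioate (C2 labile; present as its enolates; not isolated) | COC(=O)c1cc(OCc2ccccc2)c(OCc2ccccc2)cc1[C@@H](c1ccc(OCc2ccccc2)c(OCC=C)c1)C(CC(=O)OC)C(=O)OC | intermediate
10 | dimethyl (1R,2S)-1-[3-(allyloxy)-4-(benzyloxy)phenyl]-6,7-bis(benzyloxy)-4-hydroxy-1,2-dihydronaphthalene-2,3-dicarboxylate (trans; enol of the tetralone; key-step product) | COC(=O)C1=C(O)c2cc(OCc3ccccc3)c(OCc3ccccc3)cc2[C@@H](c2ccc(OCc3ccccc3)c(OCC=C)c2)[C@@H]1C(=O)OC | intermediate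
11 | dimethyl (1R,2S)-1-[3-(allyloxy)-4-(benzyloxy)phenyl]-6,7-bis(benzyloxy)-4-{[(trifluoromethyl)sulfonyl]oxy}-1,2-dihydronaphthalene-2,3-dicarboxylate | COC(=O)C1=C(OS(=O)(=O)C(F)(F)F)c2cc(OCc3ccccc3)c(OCc3ccccc3)cc2[C@@H](c2ccc(OCc3ccccc3)c(OCC=C)c2)[C@@H]1C(=O)OC | intermediate
12 | dimethyl (1R,2S)-1-[3-(allyloxy)-4-(benzyloxy)phenyl]-6,7-bis(benzyloxy)-1,2-dihydronaphthalene-2,3-dicarboxylate (not isolated) | COC(=O)C1=Cc2cc(OCc3ccccc3)c(OCc3ccccc3)cc2[C@@H](c2ccc(OCc3ccccc3)c(OCC=C)c2)[C@@H]1C(=O)OC | intermediate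
13 | dimethyl (1R,2S)-6,7-bis(benzyloxy)-1-[4-(benzyloxy)-3-hydroxyphenyl]-1,2-dihydronaphthalene-2,3-dicarboxylate | COC(=O)C1=Cc2cc(OCc3ccccc3)c(OCc3ccccc3)cc2[C@@H](c2ccc(OCc3ccccc3)c(O)c2)[C@@H]1C(=O)OC | intermediate
14 | 3,4-bis(benzyloxy)benzaldehyde | O=Cc1ccc(OCc2ccccc2)c(OCc2ccccc2)c1 | starting material
15 | 1,2-bis(benzyloxy)-4-(2,2-dibromoethenyl)benzene | BrC(Br)=Cc1ccc(OCc2ccccc2)c(OCc2ccccc2)c1 | intermediate
16 | lithium [3,4-bis(benzyloxy)phenyl]acetylide (not isolated) | [Li]C#Cc1ccc(OCc2ccccc2)c(OCc2ccccc2)c1 | intermediate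
17 | methyl 3-[3,4-bis(benzyloxy)phenyl]prop-2-ynoate | COC(=O)C#Cc1ccc(OCc2ccccc2)c(OCc2ccccc2)c1 | intermediate
18 | methyl (E)-3-[3,4-bis(benzyloxy)phenyl]-2-(tributylstannyl)prop-2-enoate (tin trans to aryl) | CCCC[Sn](CCCC)(CCCC)/C(=C/c1ccc(OCc2ccccc2)c(OCc2ccccc2)c1)C(=O)OC | intermediate
19 | methyl (E)-3-[3,4-bis(benzyloxy)phenyl]-2-iodoprop-2-enoate (iodine trans to aryl) | I/C(=C/c1ccc(OCc2ccccc2)c(OCc2ccccc2)c1)C(=O)OC | intermediate
20 | dimethyl (1R,2S)-6,7-bis(benzyloxy)-1-[4-(benzyloxy)-3-({(E)-1-[3,4-bis(benzyloxy)phenyl]-3-methoxy-3-oxoprop-1-en-2-yl}oxy)phenyl]-1,2-dihydronaphthalene-2,3-dicarboxylate | COC(=O)C1=Cc2cc(OCc3ccccc3)c(OCc3ccccc3)cc2[C@@H](c2ccc(OCc3ccccc3)c(O/C(=C/c3ccc(OCc4ccccc4)c(OCc4ccccc4)c3)C(=O)OC)c2)[C@@H]1C(=O)OC | intermediate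
21 | (1R,2S)-6,7-bis(benzyloxy)-1-[4-(benzyloxy)-3-({(E)-2-[3,4-bis(benzyloxy)phenyl]-1-carboxyethenyl}oxy)phenyl]-1,2-dihydronaphthalene-2,3-dicarboxylic acid | O=C(O)C1=Cc2cc(OCc3ccccc3)c(OCc3ccccc3)cc2[C@@H](c2ccc(OCc3ccccc3)c(O/C(=C/c3ccc(OCc4ccccc4)c(OCc4ccccc4)c3)C(=O)O)c2)[C@@H]1C(=O)O | intermediate
22 | (1R,2S)-1-[3-({(E)-1-carboxy-2-(3,4-dihydroxyphenyl)ethenyl}oxy)-4-hydroxyphenyl]-6,7-dihydroxy-1,2-dihydronaphthalene-2,3-dicarboxylic acid | O=C(O)C1=Cc2cc(O)c(O)cc2[C@@H](c2ccc(O)c(O/C(=C/c3ccc(O)c(O)c3)C(=O)O)c2)[C@@H]1C(=O)O | target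

## Step count and risks

Total step count: 15.
Longest linear sequence: 10 steps from 1 (steps 1, 3, 4, 5, 6, 7, 8, 13, 14, 15). The iodide branch from 14 adds steps 9 to 12.

**Risk 1, step 6.**
- What may go wrong: methoxide may strip the C2 methoxycarbonyl group as dimethyl carbonate instead of opening the ring. The cascade may stall after ring opening. Adventitious air may aromatise the enolate.
- Fallback, setting out from 6 and rejoining at 10, is a radical one-carbon ring expansion followed by acylation.
- Alkylation of 6 with CH2Br2 (NaH, THF/DMPU, reflux), again anti to the aryl group, should give methyl (2S,3R)-3-[3-(allyloxy)-4-(benzyloxy)phenyl]-5,6-bis(benzyloxy)-2-(bromomethyl)-1-oxo-2,3-dihydro-1H-indene-2-carboxylate F1.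
- Slow addition of Bu3SnH/AIBN in toluene at 80 °C triggers the Dowd–Beckwith ring expansion. The primary radical adds to the C4 carbonyl, and the cyclopropyloxy radical breaks C4–C2.
- After levelling of C2 with catalytic NaOMe in MeOH, this should give methyl (1R,2R)-1-[3-(allyloxy)-4-(benzyloxy)phenyl]-6,7-bis(benzyloxy)-4-oxo-1,2,3,4-tetrahydronaphthalene-2-carboxylate F2.
- C3 is the only enolisable position next to the ketone, so NaH and dimethyl carbonate in refluxing THF install the missing ester there and deliver 10.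

**Risk 2, step 4.**
- What may go wrong: discrimination between the two senses of conrotation may be weak. Cyclisation may be sluggish because the para-benzyloxy group tempers the aroyl-derived cation. The Lewis acid may strip an allyl or benzyl group on prolonged heating.
- Fallback, setting out from 5 and rejoining at 8, is a racemic cyclisation followed by resolution.
- Sc(OTf)3 in ClCH2CH2Cl without ligand should give the racemic trans keto ester. This is 6 together with its mirror image methyl (2R,3S)-3-[3-(allyloxy)-4-(benzyloxy)phenyl]-5,6-bis(benzyloxy)-1-oxo-2,3-dihydro-1H-indene-2-carboxylate F3.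
- Alkylation with 7 as in step 5 gives 8 together with its mirror image methyl (2S,3S)-3-[3-(allyloxy)-4-(benzyloxy)phenyl]-5,6-bis(benzyloxy)-2-(2-methoxy-2-oxoethyl)-1-oxo-2,3-dihydro-1H-indene-2-carboxylate F4.
- The configurationally fixed quaternary diesters are separated by preparative chromatography on a chiral stationary phase (supercritical CO2/MeOH), and 8 is carried on.

**Risk 3, step 13.**
- What may go wrong: C–O bond formation at the α-carbon of the acrylate may be slow. The alkene geometry may erode. Dehydroiodination followed by attack of the phenoxide at the β-carbon may intervene. The carbonate base may move C3=C4 out of conjugation through the C2 anion.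
- Fallback, setting out from 13 and 14 and rejoining at 20, builds the alkene by olefination instead of transferring it.
- Diazo transfer (4-acetamidobenzenesulfonyl azide, DBU, MeCN) onto commercial methyl bis(2,2,2-trifluoroethyl)phosphonoacetate gives methyl 2-[bis(2,2,2-trifluoroethoxy)phosphoryl]-2-diazoacetate F5.
- Rh2(OAc)4-catalysed O–H insertion of its carbenoid into phenol 13 (toluene, 80 °C) should give dimethyl (1R,2S)-6,7-bis(benzyloxy)-1-[4-(benzyloxy)-3-({1-[bis(2,2,2-trifluoroethoxy)phosphoryl]-2-methoxy-2-oxoethyl}oxy)phenyl]-1,2-dihydronaphthalene-2,3-dicarboxylate F6.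
- Still–Gennari olefination of aldehyde 14 with exactly one equivalent of KN(SiMe3)2 and 18-crown-6 (THF, −78 °C) places the ester cis to the new aryl group. This is the E enol ether 20.

## Further compounds

F1 | step 6 | methyl (2S,3R)-3-[3-(allyloxy)-4-(benzyloxy)phenyl]-5,6-bis(benzyloxy)-2-(bromomethyl)-1-oxo-2,3-dihydro-1H-indene-2-carboxylate | O=C1c2cc(OCc3ccccc3)c(OCc3ccccc3)cc2[C@@H](c2ccc(OCc3ccccc3)c(OCC=C)c2)[C@@]1(CBr)C(=O)OC
F2 | step 6 | methyl (1R,2R)-1-[3-(allyloxy)-4-(benzyloxy)phenyl]-6,7-bis(benzyloxy)-4-oxo-1,2,3,4-tetrahydronaphthalene-2-carboxylate (trans) | O=C1c2cc(OCc3ccccc3)c(OCc3ccccc3)cc2[C@@H](c2ccc(OCc3ccccc3)c(OCC=C)c2)[C@H](C(=O)OC)C1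
F3 | step 4 | methyl (2R,3S)-3-[3-(allyloxy)-4-(benzyloxy)phenyl]-5,6-bis(benzyloxy)-1-oxo-2,3-dihydro-1H-indene-2-carboxylate (mirror image of 6) | O=C1c2cc(OCc3ccccc3)c(OCc3ccccc3)cc2[C@H](c2ccc(OCc3ccccc3)c(OCC=C)c2)[C@H]1C(=O)OC
F4 | step 4 | methyl (2S,3S)-3-[3-(allyloxy)-4-(benzyloxy)phenyl]-5,6-bis(benzyloxy)-2-(2-methoxy-2-oxoethyl)-1-oxo-2,3-dihydro-1H-indene-2-carboxylate (mirror image of 8) | O=C1c2cc(OCc3ccccc3)c(OCc3ccccc3)cc2[C@H](c2ccc(OCc3ccccc3)c(OCC=C)c2)[C@]1(CC(=O)OC)C(=O)OC
F5 | step 13 | methyl 2-[bis(2,2,2-trifluoroethoxy)phosphoryl]-2-diazoacetate | COC(=O)C(=[N+]=[N-])P(=O)(OCC(F)(F)F)OCC(F)(F)F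
F6 | step 13 | dimethyl (1R,2S)-6,7-bis(benzyloxy)-1-[4-(benzyloxy)-3-({1-[bis(2,2,2-trifluoroethoxy)phosphoryl]-2-methoxy-2-oxoethyl}oxy)phenyl]-1,2-dihydronaphthalene-2,3-dicarboxylate (epimers at the phosphonate carbon) | COC(=O)C1=Cc2cc(OCc3ccccc3)c(OCc3ccccc3)cc2[C@@H](c2ccc(OCc3ccccc3)c(OC(C(=O)OC)P(=O)(OCC(F)(F)F)OCC(F)(F)F)c2)[C@@H]1C(=O)OC
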